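**Plan**

1. Numbering: bicycle O1–O2–C3–C4–C4a–O5–C6(=O)–C7–C7a, side chain C1'–C8'. Retrosynthesis: C4–H back to a C4–I placeholder; the C5'–C6' bond of the side-chain diene (Stille); the lactone O5–C4a bond and, in the same flask, both peroxide C–O bonds (O2–C3, O1–C7a), back to acyclic trienoic acid 18; then the central bond of its 1,3-diene (Negishi) and the chain-side alkene (carbocupration of propyne).
2. Forward: (S)-3-bromo-2-methylpropan-1-ol → Z-iodoalkene → E,Z-diene → E-iodoalkene handle → β,γ-unsaturated acid → 1,2-dioxene ring first and γ-lactone ring second in one operation → side-chain diene → removal of iodine.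
3. Enabling feature: C3, C4, C4a and C7a are the four carbons of a 2,4-dimethyl-1,3-diene. Once O2 bridges C3 and C7a, the CH2CO2H arm on C7a is γ,δ to the remaining C4=C4a alkene, so its oxygen can only close on methyl-bearing C4a, 5-exo and on its own face (cis fusion).
4. Stereochemistry: C2' from commercial (S)-3; alkene geometries from syn carbocupration, syn hydrozirconation (twice) and syn carboalumination; C3/C7a from suprafacial cycloaddition to the E,Z-diene; C4a from the tether. The diene-face isomer is removed after step 8.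

Key step: step 8

Remark: the remote C8 methyl centre of 18 is not expected to bias the face of singlet-oxygen attack, so step 8 should give the target series together with its diene-face isomer, which is removed there by chromatography; 1, 3, 6 and 21 are taken as commercial.

**Route**

Step 1
Reactants: 1 pent-3-yn-1-ol
Product: 2 tert-butyldimethyl(pent-3-yn-1-yloxy)silane
Conditions: TBSCl, imidazole, CH2Cl2, 0 °C to rt
Reagents that add atoms: tert-butyldimethylsilyl chloride, CC(C)(C)[Si](C)(C)Cl
Why: Imidazole-promoted O-silylation of a primary alcohol is routine and masks the hydroxyl for the organometallic steps; no stereocentre is formed.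

Step 2
Reactants: 3 (S)-3-bromo-2-methylpropan-1-ol
Product: 5 [(4S)-5-bromo-4-methylpent-1-yn-1-yl]tri(propan-2-yl)silane, via bromo triflate 4 (not isolated)
Conditions: Tf2O, 2,6-lutidine, CH2Cl2, −78 °C; then LiC≡CSi(i-Pr)3 [from HC≡CSi(i-Pr)3, n-BuLi], THF/DMPU, −78 to −20 °C
Reagents that add atoms: ethynyltri(propan-2-yl)silane, C#C[Si](C(C)C)(C(C)C)C(C)C
Why: Triflation followed by SN2 alkynylation: a primary triflate is displaced by a lithium acetylide at low temperature far faster than a primary bromide, and because the methyl-bearing carbon is not a reacting centre its S configuration passes unchanged into 5.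

Step 3
Reactants: 5 [(4S)-5-bromo-4-methylpent-1-yn-1-yl]tri(propan-2-yl)silane; 6 propyne
Product: 10 [(4S,6Z)-7-iodo-4,6-dimethylhept-6-en-1-yn-1-yl]tri(propan-2-yl)silane, via Grignard reagent 7 (not isolated), via alkylcopper reagent 8 (not isolated), via alkenylcopper reagent 9 (not isolated)
Conditions: Mg, Et2O, rt; CuBr·SMe2, Et2O/Me2S, −45 °C; propyne, −45 to −25 °C; I2, THF, −45 to 0 °C
Reagents that add atoms: iodine, II
Why: Grignard formation, transmetalation to copper and syn-carbocupration of propyne deliver the alkyl group to C2 and copper to C1 on the same side, so iodinolysis with retention gives the Z iodide (chain cis to iodine), while the hindered silylalkyne is not carbometalated.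

Step 4
Reactants: 2 tert-butyldimethyl(pent-3-yn-1-yloxy)silane; 10 [(4S,6Z)-7-iodo-4,6-dimethylhept-6-en-1-yn-1-yl]tri(propan-2-yl)silane
Product: 13 tert-butyldimethyl{[(3E,5Z,8R)-4,6,8-trimethyl-11-[tri(propan-2-yl)silyl]undeca-3,5-dien-10-yn-1-yl]oxy}silane, via alkenylzirconocene 11 (not isolated), via alkenylzinc chloride 12 (not isolated)
Conditions: 2, Cp2Zr(H)Cl (excess), THF, 50 °C; ZnCl2, THF, 0 °C; then 10, Pd(PPh3)4 (cat.), rt
Reagents that add atoms: none
Why: Hydrozirconation–Negishi coupling: syn addition of Zr–H across 2, with zirconium settling on the methyl-bearing carbon under equilibration by excess hydride, defines the E alkene, and transmetalation to zinc followed by Pd-catalysed sp2–sp2 coupling with 10 proceeds with retention on both partners to give the E,Z-diene, the bulky silylalkyne resisting residual Zr–H.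

Step 5
Reactants: 13 tert-butyldimethyl{[(3E,5Z,8R)-4,6,8-trimethyl-11-[tri(propan-2-yl)silyl]undeca-3,5-dien-10-yn-1-yl]oxy}silane
Product: 14 (3E,5Z,8S)-4,6,8-trimethylundeca-3,5-dien-10-yn-1-ol
Conditions: TBAF, THF, 0 °C to rt
Reagents that add atoms: none
Why: Fluoride-mediated desilylation cleaves the silyl ether and the C(sp)–Si bond in one operation and leaves the diene and the stereocentre untouched (the descriptor changes only through substituent priorities).

Step 6
Reactants: 14 (3E,5Z,8S)-4,6,8-trimethylundeca-3,5-dien-10-yn-1-ol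
Product: 16 (3E,5Z,8R,10E)-11-iodo-4,6,8,10-tetramethylundeca-3,5,10-trien-1-ol, via alkenylalane 15 (not isolated)
Conditions: AlMe3, Cp2ZrCl2 (cat.), CH2Cl2, 0 °C to rt; I2, THF, −30 °C; aq. Rochelle salt
Reagents that add atoms: trimethylaluminium, C[Al](C)C; iodine, II
Why: Negishi carboalumination (zirconium-catalysed syn methylalumination of the terminal alkyne, methyl to the internal carbon) followed by iodinolysis with retention gives the E iodoalkene, the hydroxyl being masked in the flask as its aluminium alkoxide and the trisubstituted diene being inert to carbometalation.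

Step 7
Reactants: 16 (3E,5Z,8R,10E)-11-iodo-4,6,8,10-tetramethylundeca-3,5,10-trien-1-ol
Product: 18 (3E,5Z,8R,10E)-11-iodo-4,6,8,10-tetramethylundeca-3,5,10-trienoic acid, via trienal 17 (not isolated)
Conditions: Dess–Martin periodinane, NaHCO3, CH2Cl2, 0 °C; then NaClO2, NaH2PO4, 2-methyl-2-butene, t-BuOH/H2O, 0 °C
Reagents that add atoms: sodium chlorite, [Na+].[O-]Cl=O
Why: Dess–Martin oxidation and immediate Pinnick oxidation of the crude aldehyde under buffered, non-basic conditions give the β,γ-unsaturated acid while minimising migration of the diene into conjugation with the carbonyl group.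

Step 8
Reactants: 18 (3E,5Z,8R,10E)-11-iodo-4,6,8,10-tetramethylundeca-3,5,10-trienoic acid
Product: 20 (3R,4R,4aS,7aR)-4-iodo-3-[(2S,4E)-5-iodo-2,4-dimethylpent-4-en-1-yl]-3,4a-dimethyltetrahydro-3H-furo[3,2-c][1,2]dioxin-6(4H)-one, via dihydrodioxine acid 19 (not isolated)
Conditions: O2, tetraphenylporphyrin (cat.), visible light, CH2Cl2, −30 °C; then Ar purge, I2, NaHCO3, MeCN/H2O, 0 °C, dark; chromatography removes the diene-face isomer
Reagents that add atoms: dioxygen, O=O; iodine, II
Why: Sensitised singlet oxygen adds suprafacially as a [4+2] dienophile to the s-cis form of the 3E,5Z-diene of 18 to give the 3,6-dihydro-1,2-dioxine 19 (concerted six-membered closure), and iodine then activates the remaining ring alkene so that the carboxyl oxygen attacks the methyl-bearing carbon (5-exo-trig, Markovnikov) to form the O5–C4a bond. The closest known reaction types are endoperoxide formation from acyclic 1,3-dienes and iodolactonisation of γ,δ-unsaturated acids. The diene geometry controls C3 and C7a (the two outward groups, the C3 methyl and the CH2CO2H arm, end up cis), the three-atom tether forces the lactone oxygen onto the face of that arm (cis fusion at C4a/C7a), and anti addition fixes the temporary C4 iodide. The step needs [4+2] over ene periselectivity, which the 2,4-dimethyl pattern favours by destabilising the s-trans conformer through 1,3-allylic strain, and chemoselectivity over the electron-poor iodoalkene, which neither singlet oxygen nor iodine should attack. Nothing in 18 distinguishes the two diene faces relative to the remote methyl centre, so the face isomer (all four ring centres inverted) is expected alongside 20 and is separated at this stage.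

Step 9
Reactants: 21 but-2-yn-1-ylbenzene
Product: 23 [(2E)-3-iodobut-2-en-1-yl]benzene, via alkenylzirconocene 22 (not isolated)
Conditions: Cp2Zr(H)Cl (excess), THF, 50 °C; I2, THF, 0 °C
Reagents that add atoms: iodine, II
Why: Hydrozirconation of the internal alkyne is a syn addition that, after equilibration with excess Cp2Zr(H)Cl, leaves zirconium next to the methyl group, and iodinolysis with retention gives the E iodide.

Step 10
Reactants: 23 [(2E)-3-iodobut-2-en-1-yl]benzene
Product: 25 tributyl[(2E)-4-phenylbut-2-en-2-yl]stannane, via alkenyllithium 24 (not isolated)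
Conditions: t-BuLi, Et2O, −78 °C; Bu3SnCl, −78 °C to rt
Reagents that add atoms: tributyltin chloride, CCCC[Sn](Cl)(CCCC)CCCC
Why: Lithium–iodine exchange and trapping with Bu3SnCl both occur with retention of alkene geometry at −78 °C, converting the iodide into the Stille nucleophile.

Step 11
Reactants: 20 (3R,4R,4aS,7aR)-4-iodo-3-[(2S,4E)-5-iodo-2,4-dimethylpent-4-en-1-yl]-3,4a-dimethyltetrahydro-3H-furo[3,2-c][1,2]dioxin-6(4H)-one; 25 tributyl[(2E)-4-phenylbut-2-en-2-yl]stannane
Product: 26 (3R,4R,4aS,7aR)-4-iodo-3,4a-dimethyl-3-[(2S,4E,6E)-2,4,6-trimethyl-8-phenylocta-4,6-dien-1-yl]tetrahydro-3H-furo[3,2-c][1,2]dioxin-6(4H)-one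
Conditions: Pd2(dba)3 (cat.), AsPh3, CuI (cat.), NMP, rt, dark
Reagents that add atoms: none
Why: Stille coupling: zerovalent palladium inserts into the alkenyl C–I bond in preference to the hindered secondary alkyl C–I bond, both alkene geometries are retained, and the neutral, mild conditions are of the kind that dialkyl peroxides and lactones tolerate.

Step 12
Reactants: 26 (3R,4R,4aS,7aR)-4-iodo-3,4a-dimethyl-3-[(2S,4E,6E)-2,4,6-trimethyl-8-phenylocta-4,6-dien-1-yl]tetrahydro-3H-furo[3,2-c][1,2]dioxin-6(4H)-one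
Product: 27 (3R,4aR,7aR)-3,4a-dimethyl-3-[(2S,4E,6E)-2,4,6-trimethyl-8-phenylocta-4,6-dien-1-yl]tetrahydro-3H-furo[3,2-c][1,2]dioxin-6(4H)-one
Conditions: Bu3SnH, Et3B/air (cat.), toluene, 0 °C
Reagents that add atoms: none
Why: Radical chain dehalogenation with Bu3SnH: iodine abstraction from C4 and rapid hydrogen transfer to the secondary radical (kept faster than fragmentation by a high stannane concentration at low temperature) turn C4 into a methylene and leave the three ring stereocentres and the diene geometry unchanged.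

**Compound list**

1 | pent-3-yn-1-ol | CC#CCCO | starting material
2 | tert-butyldimethyl(pent-3-yn-1-yloxy)silane | CC#CCCO[Si](C)(C)C(C)(C)C | intermediate
3 | (S)-3-bromo-2-methylpropan-1-ol | OC[C@H](C)CBr | starting material
4 | (S)-3-bromo-2-methylpropyl trifluoromethanesulfonate | FC(F)(F)S(=O)(=O)OC[C@H](C)CBr | intermediate
5 | [(4S)-5-bromo-4-methylpent-1-yn-1-yl]tri(propan-2-yl)silane | CC(C)[Si](C(C)C)(C(C)C)C#CC[C@H](C)CBr | intermediate
6 | propyne | CC#C | starting material
7 | bromo{(2S)-2-methyl-5-[tri(propan-2-yl)silyl]pent-4-yn-1-yl}magnesium (Grignard reagent of 5) | CC(C)[Si](C(C)C)(C(C)C)C#CC[C@H](C)C[Mg]Br | intermediate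
8 | {(2S)-2-methyl-5-[tri(propan-2-yl)silyl]pent-4-yn-1-yl}copper | CC(C)[Si](C(C)C)(C(C)C)C#CC[C@H](C)C[Cu] | intermediate
9 | {(1Z,4S)-2,4-dimethyl-7-[tri(propan-2-yl)silyl]hept-1-en-6-yn-1-yl}copper (chain cis to copper) | CC(C)[Si](C(C)C)(C(C)C)C#CC[C@H](C)C/C(C)=C\[Cu] | intermediate
10 | [(4S,6Z)-7-iodo-4,6-dimethylhept-6-en-1-yn-1-yl]tri(propan-2-yl)silane | CC(C)[Si](C(C)C)(C(C)C)C#CC[C@H](C)C/C(C)=C\I | intermediate
11 | chlorobis(cyclopentadienyl)[(2E)-5-(tert-butyldimethylsilyloxy)pent-2-en-2-yl]zirconium | CC(C)(C)[Si](C)(C)OCC/C=C(C)/[Zr](Cl)(C1C=CC=C1)C1C=CC=C1 | intermediate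
12 | chloro[(2E)-5-(tert-butyldimethylsilyloxy)pent-2-en-2-yl]zinc | CC(C)(C)[Si](C)(C)OCC/C=C(C)/[Zn]Cl | intermediate
13 | tert-butyldimethyl{[(3E,5Z,8R)-4,6,8-trimethyl-11-[tri(propan-2-yl)silyl]undeca-3,5-dien-10-yn-1-yl]oxy}silane | CC(C)(C)[Si](C)(C)OCC/C=C(\C)/C=C(/C)\C[C@@H](C)CC#C[Si](C(C)C)(C(C)C)C(C)C | intermediate
14 | (3E,5Z,8S)-4,6,8-trimethylundeca-3,5-dien-10-yn-1-ol | OCC/C=C(\C)/C=C(/C)\C[C@@H](C)CC#C | intermediate
15 | O-dimethylaluminium alkoxide of (3E,5Z,8R,10E)-11-(dimethylalumanyl)-4,6,8,10-tetramethylundeca-3,5,10-trien-1-ol | C[Al](C)OCC/C=C(\C)/C=C(/C)\C[C@@H](C)C/C(C)=C/[Al](C)C | intermediate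
16 | (3E,5Z,8R,10E)-11-iodo-4,6,8,10-tetramethylundeca-3,5,10-trien-1-ol | OCC/C=C(\C)/C=C(/C)\C[C@@H](C)C/C(C)=C/I | intermediate
17 | (3E,5Z,8R,10E)-11-iodo-4,6,8,10-tetramethylundeca-3,5,10-trienal | O=CC/C=C(\C)/C=C(/C)\C[C@@H](C)C/C(C)=C/I | intermediate
18 | (3E,5Z,8R,10E)-11-iodo-4,6,8,10-tetramethylundeca-3,5,10-trienoic acid | OC(=O)C/C=C(\C)/C=C(/C)\C[C@@H](C)C/C(C)=C/I | intermediate
19 | 2-{(3R,6R)-6-[(2S,4E)-5-iodo-2,4-dimethylpent-4-en-1-yl]-4,6-dimethyl-3,6-dihydro-1,2-dioxin-3-yl}acetic acid | I/C=C(C)/C[C@H](C)C[C@]1(C)C=C(C)[C@@H](CC(O)=O)OO1 | intermediate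
20 | (3R,4R,4aS,7aR)-4-iodo-3-[(2S,4E)-5-iodo-2,4-dimethylpent-4-en-1-yl]-3,4a-dimethyltetrahydro-3H-furo[3,2-c][1,2]dioxin-6(4H)-one | I/C=C(C)/C[C@H](C)C[C@]1(C)[C@H](I)[C@@]2(C)OC(=O)C[C@H]2OO1 | intermediate
21 | but-2-yn-1-ylbenzene (1-phenyl-2-butyne) | CC#CCc1ccccc1 | starting material
22 | chlorobis(cyclopentadienyl)[(2E)-4-phenylbut-2-en-2-yl]zirconium | Cl[Zr](C1C=CC=C1)(C1C=CC=C1)/C(C)=C/Cc1ccccc1 | intermediate
23 | [(2E)-3-iodobut-2-en-1-yl]benzene | I/C(C)=C/Cc1ccccc1 | intermediate
24 | (4-phenylbut-2-en-2-yl)lithium, lithium trans to the benzyl group (formally 2Z because Li ranks below C) | [Li]/C(C)=C/Cc1ccccc1 | intermediate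
25 | tributyl[(2E)-4-phenylbut-2-en-2-yl]stannane | CCCC[Sn](CCCC)(CCCC)/C(C)=C/Cc1ccccc1 | intermediate
26 | (3R,4R,4aS,7aR)-4-iodo-3,4a-dimethyl-3-[(2S,4E,6E)-2,4,6-trimethyl-8-phenylocta-4,6-dien-1-yl]tetrahydro-3H-furo[3,2-c][1,2]dioxin-6(4H)-one | CC(=C\Cc1ccccc1)/C=C(\C)C[C@H](C)C[C@]1(C)[C@H](I)[C@@]2(C)OC(=O)C[C@H]2OO1 | intermediate
27 | (3R,4aR,7aR)-3,4a-dimethyl-3-[(2S,4E,6E)-2,4,6-trimethyl-8-phenylocta-4,6-dien-1-yl]tetrahydro-3H-furo[3,2-c][1,2]dioxin-6(4H)-one | CC(=C\Cc1ccccc1)/C=C(\C)C[C@H](C)C[C@]1(C)C[C@@]2(C)OC(=O)C[C@H]2OO1 | target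

**Step count**

Total: 12 steps. Longest linear sequence: 9 steps (3 → 27 through steps 2, 3, 4, 5, 6, 7, 8, 11 and 12).

**Steps most likely to fail, with fallbacks**

Step 8. What may go wrong: ene-type hydroperoxidation of the trisubstituted alkenes outrunning the cycloaddition; unbiased attack on both diene faces; loss of the unpurified dihydrodioxine acid through base-induced O–O cleavage; double-bond migration of 18 before it reacts. The fallback sets out from 16 and returns at 19. The photo-oxygenation is moved ahead of the oxidation to the acid. Alcohol 16 is photo-oxygenated (O2, tetraphenylporphyrin, visible light, CH2Cl2) to the neutral dihydrodioxine alcohol F1, which can be chromatographed free of ene products and of its face isomer. F1 is oxidised with TEMPO/PhI(OAc)2 in aqueous MeCN through the dihydrodioxine aldehyde F2 to acid 19, and iodolactonisation as in the second half of step 8 continues to 20. This also bypasses the isomerisation-prone acid 18.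

Step 11. What may go wrong: slow tin-to-palladium transfer from the α-methyl alkenylstannane, which gives time for reductive O–O cleavage by the low-valent metal or its ligand and for oxidative addition at the sp3 C–I bond. The fallback sets out from 23 and returns at 26. Lithium–iodine exchange of 23 (t-BuLi, −78 °C, through 24) and transmetalation with ZnCl2 give the alkenylzinc chloride F3. Negishi coupling of F3 with 20 (Pd(PPh3)4, THF, 0 °C) gives 26. Zinc-to-palladium transfer is fast at low temperature, so the peroxide is exposed to the catalyst only briefly.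

Step 12. What may go wrong: fragmentation of the C4 radical toward the neighbouring peroxide (loss of the O–O bridge), and addition of tin radicals to the side-chain diene with hydrostannation or E/Z scrambling. The fallback sets out from 15 and returns at 27. The order of reduction and coupling is exchanged by using a bromoalkene as the coupling handle. Alkenylalane 15 is quenched with N-bromosuccinimide instead of iodine to give the bromo trienol F4. Steps 7 and 8 are repeated on it (bromo trienal F5, bromo trienoic acid F6, bromo dihydrodioxine acid F7) to give the bromoalkenyl iodolactone F8. Bu3SnH/Et3B then reduces the sp3 C–I bond, which reacts with tin radicals far faster than an alkenyl bromide, to give the bromoalkenyl lactone F9 with no diene present. Negishi coupling of F9 with the zinc reagent F3 of the preceding fallback (Pd(PPh3)4, THF, rt) gives 27.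

**Further compounds**

F1 | step 8 | 2-{(3R,6R)-6-[(2S,4E)-5-iodo-2,4-dimethylpent-4-en-1-yl]-4,6-dimethyl-3,6-dihydro-1,2-dioxin-3-yl}ethan-1-ol | I/C=C(C)/C[C@H](C)C[C@]1(C)C=C(C)[C@@H](CCO)OO1
F2 | step 8 | 2-{(3R,6R)-6-[(2S,4E)-5-iodo-2,4-dimethylpent-4-en-1-yl]-4,6-dimethyl-3,6-dihydro-1,2-dioxin-3-yl}acetaldehyde | I/C=C(C)/C[C@H](C)C[C@]1(C)C=C(C)[C@@H](CC=O)OO1
F3 | step 11 | chloro[(2E)-4-phenylbut-2-en-2-yl]zinc | Cl[Zn]/C(C)=C/Cc1ccccc1
F4 | step 12 | (3E,5Z,8R,10E)-11-bromo-4,6,8,10-tetramethylundeca-3,5,10-trien-1-ol | OCC/C=C(\C)/C=C(/C)\C[C@@H](C)C/C(C)=C/Br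
F5 | step 12 | (3E,5Z,8R,10E)-11-bromo-4,6,8,10-tetramethylundeca-3,5,10-trienal | O=CC/C=C(\C)/C=C(/C)\C[C@@H](C)C/C(C)=C/Br
F6 | step 12 | (3E,5Z,8R,10E)-11-bromo-4,6,8,10-tetramethylundeca-3,5,10-trienoic acid | OC(=O)C/C=C(\C)/C=C(/C)\C[C@@H](C)C/C(C)=C/Br
F7 | step 12 | 2-{(3R,6R)-6-[(2S,4E)-5-bromo-2,4-dimethylpent-4-en-1-yl]-4,6-dimethyl-3,6-dihydro-1,2-dioxin-3-yl}acetic acid | Br/C=C(C)/C[C@H](C)C[C@]1(C)C=C(C)[C@@H](CC(O)=O)OO1
F8 | step 12 | (3R,4R,4aS,7aR)-3-[(2S,4E)-5-bromo-2,4-dimethylpent-4-en-1-yl]-4-iodo-3,4a-dimethyltetrahydro-3H-furo[3,2-c][1,2]dioxin-6(4H)-one | Br/C=C(C)/C[C@H](C)C[C@]1(C)[C@H](I)[C@@]2(C)OC(=O)C[C@H]2OO1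
F9 | step 12 | (3R,4aR,7aR)-3-[(2S,4E)-5-bromo-2,4-dimethylpent-4-en-1-yl]-3,4a-dimethyltetrahydro-3H-furo[3,2-c][1,2]dioxin-6(4H)-one | Br/C=C(C)/C[C@H](C)C[C@]1(C)C[C@@]2(C)OC(=O)C[C@H]2OO1
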